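The furofuran is cut at C8–C9 and at the C7–aryl bond. C9 of ring B (O, C7', C8', C8, C9) is an isolated O-bound methylene on fusion carbon C8, and C7 of ring A (O, C7, C8, C8', C9') is the guaiacyl-bearing ether carbon, so C8=C7 can be a dihydrofuran enol ether. In one flask a formaldehyde acetal on the C7' oxygen is ionised, C8 closes ring B, and a diarylzinc arylates the new C7 cation, creating C8 and C7. The precursor, a (2,3-dihydrofuran-3-yl)(aryl)methyl methoxymethyl ether, carries only C7' and C8' from one anti aldol; its phenol is a mesylate, which suppresses benzylic ionisation at C7'.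

Key step: step 11

Numbering remark: lignan locants are used; C7–C9 belong to the guaiacyl unit, C7'–C9' to the syringyl unit of the furofuran, C7''–C9'' to the arylglycerol unit.

Design remark: the syringyl oxygen is carried as a methanesulfonate through the cationic step, because a 4-silyloxy or 4-alkoxy aryl group would make the C7'–O bond a latent quinone methide under TMSOTf; the sulfonate also makes the aldehyde a better aldol acceptor and the arene less prone to attack by ozone.

Assumption on chemistry: the MgCl2-catalysed anti aldol of the (S)-benzyl oxazolidinone is taken to follow the chelated-enolate model (aldehyde on the enolate face remote from benzyl), which gives the (2R,3S) adduct needed here.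

Assumption on supply: 4-(benzyloxy)-3,5-dimethoxybenzaldehyde is taken as a catalogue compound.

Step 1
Reactants: 1 (4S)-4-benzyl-1,3-oxazolidin-2-one; 2 pent-4-enoic acid
Product: 4 (4S)-4-benzyl-3-(pent-4-enoyl)-1,3-oxazolidin-2-one, via pivalic mixed anhydride 3 (not isolated)
Conditions: 2, PivCl, Et3N, THF, −20 °C; then LiCl, 1, −20 °C → rt
Reagents that add atoms: none
Why: The acid is activated as its mixed pivalic anhydride, and the oxazolidinone, acidified by LiCl and deprotonated by Et3N, is acylated at the less hindered carbonyl (nucleophilic acyl substitution), the standard mild entry to such imides.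

Step 2
Reactants: 5 syringaldehyde (4-hydroxy-3,5-dimethoxybenzaldehyde)
Product: 6 4-formyl-2,6-dimethoxyphenyl methanesulfonate
Conditions: MsCl, Et3N, CH2Cl2, 0 °C
Reagents that add atoms: methanesulfonyl chloride, CS(=O)(=O)Cl
Why: O-sulfonylation of a phenol with MsCl/Et3N is routine even between two ortho methoxy groups, and it installs the electron-poor group that later protects the C7' benzylic position.

Step 3
Reactants: 4 (4S)-4-benzyl-3-(pent-4-enoyl)-1,3-oxazolidin-2-one; 6 4-formyl-2,6-dimethoxyphenyl methanesulfonate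
Product: 8 (4S)-4-benzyl-3-[(2R)-2-{(S)-hydroxy[3,5-dimethoxy-4-(methylsulfonyloxy)phenyl]methyl}pent-4-enoyl]-1,3-oxazolidin-2-one, via aldol trimethylsilyl ether 7 (not isolated)
Conditions: MgCl2 (0.2 equiv), Et3N, TMSCl, EtOAc, 23 °C; then MeOH, CF3CO2H (cat.)
Reagents that add atoms: none
Why: In this Evans MgCl2-catalysed direct anti aldol the chelated (Z)-magnesium enolate of 4 should add to the aromatic aldehyde through a boat transition state on the face remote from the benzyl group, setting C8' (R in 8) and C7' (S) anti, while silylation of the aldolate by TMSCl turns the catalyst over and blocks retro-aldol before mild acidic methanol frees the alcohol.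

Step 4
Reactants: 8 the anti aldol adduct
Product: 9 (4S)-4-benzyl-3-[(2R)-2-{(S)-[3,5-dimethoxy-4-(methylsulfonyloxy)phenyl](methoxymethoxy)methyl}pent-4-enoyl]-1,3-oxazolidin-2-one
Conditions: MOMCl, iPr2NEt, Bu4NI (cat.), CH2Cl2, 0 → 40 °C
Reagents that add atoms: chloromethyl methyl ether, COCCl
Why: O-alkylation of the secondary alcohol with the α-chloro ether under a hindered amine (methoxymethyl ether formation) installs the formaldehyde acetal that is both protecting group and latent C9 electrophile, under conditions too mild to enolise C8' or trigger retro-aldol.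

Step 5
Reactants: 9 the methoxymethyl ether imide
Product: 10 4-[(1S,2S)-2-(hydroxymethyl)-1-(methoxymethoxy)pent-4-en-1-yl]-2,6-dimethoxyphenyl methanesulfonate
Conditions: LiBH4, MeOH (1 equiv), THF, 0 °C
Reagents that add atoms: none
Why: Reductive cleavage of the N-acyl oxazolidinone by LiBH4 (hydride addition to the exocyclic carbonyl) should give the C9' primary alcohol and return the auxiliary without touching the aryl mesylate, the acetal or the alkene.

Step 6
Reactants: 10 the homoallylic primary alcohol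
Product: 13 4-{(S)-[(3S)-5-hydroxyoxolan-3-yl](methoxymethoxy)methyl}-2,6-dimethoxyphenyl methanesulfonate, via 1,2,4-trioxolane 11 (not isolated), via hydroxy aldehyde 12 (not isolated)
Conditions: O3, CH2Cl2, −78 °C, Sudan Red 7B as end-point indicator; then PPh3, −78 °C → rt
Reagents that add atoms: ozone, O=[O+][O-]
Why: Ozonolysis of the terminal alkene (Criegee mechanism) with reductive work-up gives the γ-hydroxy aldehyde, which should close to the five-membered lactol (expected as an anomer mixture) because the C9' hydroxyl is the only free one.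

Step 7
Reactants: 13 the lactol
Product: 15 4-{(S)-[(3S)-2,3-dihydrofuran-3-yl](methoxymethoxy)methyl}-2,6-dimethoxyphenyl methanesulfonate, via anomeric mesylate 14 (not isolated)
Conditions: MsCl, Et3N, CH2Cl2, −20 °C → reflux
Reagents that add atoms: none
Why: Sulfonylation of the lactol hydroxyl followed by amine-mediated elimination through the C7 oxocarbenium ion (lactol dehydration to a cyclic enol ether) can place the double bond only between C7 and C8, the single β-position that carries hydrogen.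

Step 8
Reactants: 16 4-bromo-2-methoxyphenol
Product: 17 1-(benzyloxy)-4-bromo-2-methoxybenzene
Conditions: BnBr, K2CO3, DMF, rt
Reagents that add atoms: benzyl bromide, BrCc1ccccc1
Why: Williamson ether synthesis on the phenoxide is routine and leaves the aryl bromide untouched.

Step 9
Reactants: 17 1-(benzyloxy)-4-bromo-2-methoxybenzene
Product: 19 [4-(benzyloxy)-3-methoxyphenyl]zinc chloride as a THF solution, via aryllithium 18 (not isolated)
Conditions: n-BuLi (1.0 equiv), THF, −78 °C; ZnCl2 (1.0 equiv), THF, −78 → 0 °C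
Reagents that add atoms: zinc dichloride, Cl[Zn]Cl
Why: Bromine–lithium exchange followed by transmetallation with one equivalent of ZnCl2 is the standard entry to an arylzinc halide; the position of bromine fixes the regiochemistry and the 1:1 stoichiometry leaves exactly one aryl group on zinc.

Step 10
Reactants: 19 [4-(benzyloxy)-3-methoxyphenyl]zinc chloride; 17 1-(benzyloxy)-4-bromo-2-methoxybenzene
Product: 21 bis[4-(benzyloxy)-3-methoxyphenyl]zinc as a toluene solution, via arylmagnesium bromide 20 (not isolated)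
Conditions: 17, Mg turnings, THF, 40 °C (separate flask, titrated); added to 19 (1.0 equiv), 0 °C → rt; 1,4-dioxane; filtration; solvent exchanged for toluene
Reagents that add atoms: none
Why: Transmetallation of the Grignard reagent onto the arylzinc chloride (ligand exchange at zinc) delivers the second aryl group; titrating each organometallic keeps zincate and free aryl-metal out of the next step, and dioxane precipitates the magnesium halide so that little halide reaches the TMSOTf step.

Step 11
Reactants: 15 the dihydrofuranyl methoxymethyl ether; 21 bis[4-(benzyloxy)-3-methoxyphenyl]zinc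
Product: 25 4-[(1S,2S,5S,6R)-6-(4-benzyloxy-3-methoxyphenyl)-3,7-dioxabicyclo[3.3.0]octan-2-yl]-2,6-dimethoxyphenyl methanesulfonate, via O-methylene oxocarbenium triflate 22 (not isolated), via bicyclic C7 oxocarbenium triflate 23 (not isolated), via 7-methoxy acetal 24 (not isolated)
Conditions: TMSOTf (1.2 equiv), 2,6-di-tert-butyl-4-methylpyridine (0.3 equiv), CH2Cl2, −78 °C; then 21 (1.5 equiv) in toluene, −78 → −30 °C; Et3N quench
Reagents that add atoms: none
Why: Proposed new method: TMSOTf silylates the terminal methoxy oxygen of the formaldehyde acetal and expels MeOSiMe3, the O-methylene oxocarbenium ion 22 is attacked by the nucleophilic β-carbon C8 of the enol ether to form C8–C9, and the resulting C7 oxocarbenium ion 23, buffered as its methyl acetal 24, is arylated by the diarylzinc. The closest known reaction types are the Lewis-acid (Prins-type) cyclisation of acetal-derived oxocarbenium ions onto 2,3-dihydrofurans and the addition of arylzinc reagents to furanosyl oxocarbenium ions, and only their union in one flask is untested. Ring B closes in a five-membered mode that is endo with respect to the O=CH2 cation and exo with respect to the C7=C8 enol ether. C8 is controlled by the tether, which reaches the enol ether only on the face bearing the C8'–C7' bond and so can give only the cis-fused bicycle, and C7 is controlled by approach of the arylzinc to the convex face of the cup-shaped cation, away from the endo aryl group, which should place the guaiacyl group exo (C7 R, C8 S). The step needs ionisation at the acetal carbon and not at the benzylic C7'–O bond, and the electron-poor 4-mesyloxy aryl group, the hindered pyridine base and the low temperature secure this.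

Step 12
Reactants: 25 the furofuran aryl mesylate
Product: 26 4-[(1S,2S,5S,6R)-6-(4-benzyloxy-3-methoxyphenyl)-3,7-dioxabicyclo[3.3.0]octan-2-yl]-2,6-dimethoxyphenol
Conditions: LiN(iPr)2 (3 equiv), THF, −78 → 0 °C; aq. NH4Cl
Reagents that add atoms: none
Why: Base-induced cleavage of the aryl methanesulfonate (α-deprotonation of the mesyl group and E1cB loss of sulfene) should release the phenoxide at low temperature under conditions to which the ether-only furofuran and the benzyl ether are inert.

Step 13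
Reactants: 1 (4S)-4-benzyl-1,3-oxazolidin-2-one; 27 bromoacetyl bromide
Product: 29 (4S)-4-benzyl-3-(bromoacetyl)-1,3-oxazolidin-2-one, via N-lithio oxazolidinone 28 (not isolated)
Conditions: n-BuLi, THF, −78 °C; then 27, −78 °C
Reagents that add atoms: none
Why: N-acylation of the lithiated oxazolidinone at the acyl bromide terminus (nucleophilic acyl substitution) gives the α-bromo imide, the C–Br bond being spared at −78 °C.

Step 14
Reactants: 26 the furofuran phenol; 29 (4S)-4-benzyl-3-(bromoacetyl)-1,3-oxazolidin-2-one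
Product: 30 (4S)-4-benzyl-3-({4-[(1S,2S,5S,6R)-6-(4-benzyloxy-3-methoxyphenyl)-3,7-dioxabicyclo[3.3.0]octan-2-yl]-2,6-dimethoxyphenoxy}acetyl)-1,3-oxazolidin-2-one
Conditions: K2CO3, acetone, rt
Reagents that add atoms: none
Why: In this Williamson O-alkylation the phenoxide displaces bromide from the activated α-bromo imide by SN2, a reaction that tolerates two flanking methoxy groups as in standard preparations of arylglycerol aryl ethers.

Step 15
Reactants: 30 the aryloxyacetyl imide; 31 4-(benzyloxy)-3,5-dimethoxybenzaldehyde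
Product: 34 (4S)-4-benzyl-3-[(2S,3R)-3-(4-benzyloxy-3,5-dimethoxyphenyl)-3-hydroxy-2-{4-[(1S,2S,5S,6R)-6-(4-benzyloxy-3-methoxyphenyl)-3,7-dioxabicyclo[3.3.0]octan-2-yl]-2,6-dimethoxyphenoxy}propanoyl]-1,3-oxazolidin-2-one, via dibutylboron enolate 32 (not isolated), via dibutylboron aldolate 33 (not isolated)
Conditions: Bu2BOTf, iPr2NEt, CH2Cl2, −78 → 0 °C; 31, −78 → 0 °C; pH 7 buffer, MeOH, H2O2, 0 °C
Reagents that add atoms: none
Why: In this Evans boron-mediated syn aldol of a glycolate imide the (Z)-dibutylboron enolate should react through a closed Zimmerman–Traxler chair, the aldehyde approaching the enolate face opposite the benzyl group of the dipole-minimised auxiliary, which sets C8'' (S in 34) and C7'' (R) syn, that is threo after reduction.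

Step 16
Reactants: 34 the syn aldol adduct
Product: 35 (1R,2R)-1-(4-benzyloxy-3,5-dimethoxyphenyl)-2-{4-[(1S,2S,5S,6R)-6-(4-benzyloxy-3-methoxyphenyl)-3,7-dioxabicyclo[3.3.0]octan-2-yl]-2,6-dimethoxyphenoxy}propane-1,3-diol
Conditions: LiBH4, MeOH (1 equiv), THF, 0 °C
Reagents that add atoms: none
Why: Reductive removal of the oxazolidinone with LiBH4 converts the imide carbonyl into the C9'' primary alcohol under conditions that are not expected to epimerise C8''.

Step 17
Reactants: 35 the bis(benzyl ether) diol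
Product: 36 (1R,2R)-1-(4-hydroxy-3,5-dimethoxyphenyl)-2-{4-[(1S,2S,5S,6R)-6-(4-hydroxy-3-methoxyphenyl)-3,7-dioxabicyclo[3.3.0]octan-2-yl]-2,6-dimethoxyphenoxy}propane-1,3-diol (CNP0317965.1)
Conditions: H2 (1 atm), 10% Pd/C, EtOAc–MeOH, rt, stopped at full debenzylation
Reagents that add atoms: none
Why: Catalytic hydrogenolysis of the two aryl benzyl ethers over palladium under neutral conditions should be much faster than cleavage of the dialkyl benzylic C–O bonds of the furofuran or of the benzylic alcohol.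

Compound list

1 | (4S)-4-benzyl-1,3-oxazolidin-2-one | O=C1N[C@@H](Cc2ccccc2)CO1 | starting material
2 | pent-4-enoic acid | C=CCCC(=O)O | starting material
3 | pent-4-enoic pivalic anhydride (2,2-dimethylpropanoic pent-4-enoic anhydride) | C=CCCC(=O)OC(=O)C(C)(C)C | intermediate
4 | (4S)-4-benzyl-3-(pent-4-enoyl)-1,3-oxazolidin-2-one | C=CCCC(=O)N1[C@@H](Cc2ccccc2)COC1=O | intermediate
5 | syringaldehyde | COc1cc(C=O)cc(OC)c1O | starting material
6 | 4-formyl-2,6-dimethoxyphenyl methanesulfonate | COc1cc(C=O)cc(OC)c1OS(C)(=O)=O | intermediate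
7 | O-trimethylsilyl ether of 8 | C[Si](C)(C)O[C@@H]([C@@H](CC=C)C(=O)N1[C@@H](Cc2ccccc2)COC1=O)c1cc(OC)c(OS(C)(=O)=O)c(OC)c1 | intermediate
8 | (4S)-4-benzyl-3-[(2R)-2-{(S)-hydroxy[3,5-dimethoxy-4-(methylsulfonyloxy)phenyl]methyl}pent-4-enoyl]-1,3-oxazolidin-2-one (anti aldol; C8' R, C7' S) | O[C@@H]([C@@H](CC=C)C(=O)N1[C@@H](Cc2ccccc2)COC1=O)c1cc(OC)c(OS(C)(=O)=O)c(OC)c1 | intermediate
9 | methoxymethyl ether of 8 | COCO[C@@H]([C@@H](CC=C)C(=O)N1[C@@H](Cc2ccccc2)COC1=O)c1cc(OC)c(OS(C)(=O)=O)c(OC)c1 | intermediate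
10 | 4-[(1S,2S)-2-(hydroxymethyl)-1-(methoxymethoxy)pent-4-en-1-yl]-2,6-dimethoxyphenyl methanesulfonate | COCO[C@@H]([C@@H](CC=C)CO)c1cc(OC)c(OS(C)(=O)=O)c(OC)c1 | intermediate
11 | 4-[(1S,2S)-2-(hydroxymethyl)-1-(methoxymethoxy)-3-(1,2,4-trioxolan-3-yl)propyl]-2,6-dimethoxyphenyl methanesulfonate (ozonide, epimers at the trioxolane carbon) | COCO[C@@H]([C@@H](CC1OCOO1)CO)c1cc(OC)c(OS(C)(=O)=O)c(OC)c1 | intermediate
12 | 4-[(1S,2S)-2-(hydroxymethyl)-1-(methoxymethoxy)-4-oxobutyl]-2,6-dimethoxyphenyl methanesulfonate | COCO[C@@H]([C@@H](CC=O)CO)c1cc(OC)c(OS(C)(=O)=O)c(OC)c1 | intermediate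
13 | 4-{(S)-[(3S)-5-hydroxyoxolan-3-yl](methoxymethoxy)methyl}-2,6-dimethoxyphenyl methanesulfonate (lactol, both anomers) | COCO[C@@H]([C@@H]1COC(O)C1)c1cc(OC)c(OS(C)(=O)=O)c(OC)c1 | intermediate
14 | anomeric methanesulfonate of 13 | COCO[C@@H]([C@@H]1COC(OS(C)(=O)=O)C1)c1cc(OC)c(OS(C)(=O)=O)c(OC)c1 | intermediate
15 | 4-{(S)-[(3S)-2,3-dihydrofuran-3-yl](methoxymethoxy)methyl}-2,6-dimethoxyphenyl methanesulfonate (key-step precursor) | COCO[C@@H]([C@@H]1COC=C1)c1cc(OC)c(OS(C)(=O)=O)c(OC)c1 | intermediate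
16 | 4-bromo-2-methoxyphenol | COc1cc(Br)ccc1O | starting material
17 | 1-(benzyloxy)-4-bromo-2-methoxybenzene | COc1cc(Br)ccc1OCc1ccccc1 | intermediate
18 | [4-(benzyloxy)-3-methoxyphenyl]lithium | [Li]c1ccc(OCc2ccccc2)c(OC)c1 | intermediate
19 | [4-(benzyloxy)-3-methoxyphenyl]zinc chloride | COc1cc([Zn]Cl)ccc1OCc1ccccc1 | intermediate
20 | [4-(benzyloxy)-3-methoxyphenyl]magnesium bromide | COc1cc([Mg]Br)ccc1OCc1ccccc1 | intermediate
21 | bis[4-(benzyloxy)-3-methoxyphenyl]zinc | COc1cc([Zn]c2ccc(OCc3ccccc3)c(OC)c2)ccc1OCc1ccccc1 | intermediate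
22 | methylidene{(S)-[(3S)-2,3-dihydrofuran-3-yl][3,5-dimethoxy-4-(methylsulfonyloxy)phenyl]methyl}oxonium triflate | C=[O+][C@@H]([C@@H]1COC=C1)c1cc(OC)c(OS(C)(=O)=O)c(OC)c1.[O-]S(=O)(=O)C(F)(F)F | intermediate
23 | cis-fused bicyclic oxocarbenium triflate, ring A O=C7 cation, aryl on C7' endo (C8 S, C8' S, C7' S) | C1=[O+]C[C@@H]2[C@H]1CO[C@@H]2c1cc(OC)c(OS(C)(=O)=O)c(OC)c1.[O-]S(=O)(=O)C(F)(F)F | intermediate
24 | 4-[(1S,2S,5S)-6-methoxy-3,7-dioxabicyclo[3.3.0]octan-2-yl]-2,6-dimethoxyphenyl methanesulfonate (7-methoxy acetal, both C7 epimers) | COC1OC[C@@H]2[C@H]1CO[C@@H]2c1cc(OC)c(OS(C)(=O)=O)c(OC)c1 | intermediate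
25 | 4-[(1S,2S,5S,6R)-6-(4-benzyloxy-3-methoxyphenyl)-3,7-dioxabicyclo[3.3.0]octan-2-yl]-2,6-dimethoxyphenyl methanesulfonate (C7 R, C8 S, C7' S, C8' S; guaiacyl exo, syringyl endo) | COc1cc([C@@H]2OC[C@@H]3[C@H]2CO[C@@H]3c2cc(OC)c(OS(C)(=O)=O)c(OC)c2)ccc1OCc1ccccc1 | intermediate
26 | 4-[(1S,2S,5S,6R)-6-(4-benzyloxy-3-methoxyphenyl)-3,7-dioxabicyclo[3.3.0]octan-2-yl]-2,6-dimethoxyphenol | COc1cc([C@@H]2OC[C@@H]3[C@H]2CO[C@@H]3c2cc(OC)c(O)c(OC)c2)ccc1OCc1ccccc1 | intermediate
27 | bromoacetyl bromide | BrCC(Br)=O | starting material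
28 | N-lithio-(4S)-4-benzyl-1,3-oxazolidin-2-one | [Li]N1[C@@H](Cc2ccccc2)COC1=O | intermediate
29 | (4S)-4-benzyl-3-(bromoacetyl)-1,3-oxazolidin-2-one | BrCC(=O)N1[C@@H](Cc2ccccc2)COC1=O | intermediate
30 | (4S)-4-benzyl-3-({4-[(1S,2S,5S,6R)-6-(4-benzyloxy-3-methoxyphenyl)-3,7-dioxabicyclo[3.3.0]octan-2-yl]-2,6-dimethoxyphenoxy}acetyl)-1,3-oxazolidin-2-one | COc1cc([C@@H]2OC[C@@H]3[C@H]2CO[C@@H]3c2cc(OC)c(OCC(=O)N4[C@@H](Cc5ccccc5)COC4=O)c(OC)c2)ccc1OCc1ccccc1 | intermediate
31 | 4-(benzyloxy)-3,5-dimethoxybenzaldehyde | COc1cc(C=O)cc(OC)c1OCc1ccccc1 | starting material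
32 | (Z)-dibutylboron enolate of 30 | COc1cc([C@@H]2OC[C@@H]3[C@H]2CO[C@@H]3c2cc(OC)c(O/C=C(\OB(CCCC)CCCC)N4[C@@H](Cc5ccccc5)COC4=O)c(OC)c2)ccc1OCc1ccccc1 | intermediate
33 | O-dibutylboryl aldolate of 34 | COc1cc([C@@H]2OC[C@@H]3[C@H]2CO[C@@H]3c2cc(OC)c(O[C@H](C(=O)N4[C@@H](Cc5ccccc5)COC4=O)[C@H](OB(CCCC)CCCC)c4cc(OC)c(OCc5ccccc5)c(OC)c4)c(OC)c2)ccc1OCc1ccccc1 | intermediate
34 | (4S)-4-benzyl-3-[(2S,3R)-3-(4-benzyloxy-3,5-dimethoxyphenyl)-3-hydroxy-2-{4-[(1S,2S,5S,6R)-6-(4-benzyloxy-3-methoxyphenyl)-3,7-dioxabicyclo[3.3.0]octan-2-yl]-2,6-dimethoxyphenoxy}propanoyl]-1,3-oxazolidin-2-one | COc1cc([C@@H]2OC[C@@H]3[C@H]2CO[C@@H]3c2cc(OC)c(O[C@H](C(=O)N4[C@@H](Cc5ccccc5)COC4=O)[C@H](O)c4cc(OC)c(OCc5ccccc5)c(OC)c4)c(OC)c2)ccc1OCc1ccccc1 | intermediate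
35 | (1R,2R)-1-(4-benzyloxy-3,5-dimethoxyphenyl)-2-{4-[(1S,2S,5S,6R)-6-(4-benzyloxy-3-methoxyphenyl)-3,7-dioxabicyclo[3.3.0]octan-2-yl]-2,6-dimethoxyphenoxy}propane-1,3-diol | COc1cc([C@@H]2OC[C@@H]3[C@H]2CO[C@@H]3c2cc(OC)c(O[C@H](CO)[C@H](O)c4cc(OC)c(OCc5ccccc5)c(OC)c4)c(OC)c2)ccc1OCc1ccccc1 | intermediate
36 | (1R,2R)-1-(4-hydroxy-3,5-dimethoxyphenyl)-2-{4-[(1S,2S,5S,6R)-6-(4-hydroxy-3-methoxyphenyl)-3,7-dioxabicyclo[3.3.0]octan-2-yl]-2,6-dimethoxyphenoxy}propane-1,3-diol | COc1cc([C@@H]2OC[C@@H]3[C@H]2CO[C@@H]3c2cc(OC)c(O[C@H](CO)[C@H](O)c3cc(OC)c(O)c(OC)c3)c(OC)c2)ccc1O | target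

Total step count: 17. Longest linear sequence: 12 steps (2, 3, 4, 5, 6, 7, 11, 12, 14, 15, 16, 17 from syringaldehyde; the same length from 1 and 2 through step 1).

Steps most likely to fail

1. Step 11 (Proposed new method). The benzylic C7'–O bond may ionise, or the enol ether may be protonated, in competition with ionisation at the acetal carbon. Aryl transfer from zinc may also be too slow, so that the bicyclic cation stalls as its methyl acetal or loses a proton. The fallback uses known chemistry and sets out from 15. Catalytic TMSOTf (0.1 equiv) with 2,6-di-tert-butyl-4-methylpyridine in CH2Cl2 at −78 °C performs only the acetal-to-dihydrofuran cyclisation and should give the bicyclic methyl acetal 24, which is isolated. Benzenesulfinic acid with CaCl2 in CH2Cl2 then exchanges methoxide for sulfinate to give the anomeric phenyl sulfone, 4-[(1S,2S,5S)-6-(phenylsulfonyl)-3,7-dioxabicyclo[3.3.0]octan-2-yl]-2,6-dimethoxyphenyl methanesulfonate F1. Displacement of the sulfone by diarylzinc 21 with ZnBr2 in THF at room temperature, an established substitution of 2-sulfonyl cyclic ethers by organozinc reagents through the same C7 oxocarbenium ion and convex-face attack, returns to 25.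

2. Step 15. Enolisation of the bulky aryloxyacetyl imide may be incomplete, facial selectivity may erode, or Bu2BOTf may open the benzylic furofuran ethers. The fallback drops the auxiliary and the boron Lewis acid and sets out from phenol 26. Alkylation with ethyl bromoacetate (K2CO3, acetone) gives the ethyl aryloxyacetate F2. Its lithium enolate (LiN(iPr)2, THF, −78 °C) adds to aldehyde 31 to give the β-hydroxy ester F3 as a mixture of C7''/C8'' isomers. Dess–Martin periodinane converts this into the β-keto ester F4, whose C8'' epimers interconvert. Noyori-type asymmetric transfer hydrogenation with dynamic kinetic resolution (RuCl(p-cymene)[(S,S)-TsDPEN], HCO2H/Et3N) is syn-selective for α-alkoxy β-keto esters. With the ligand enantiomer that the usual aryl ketone model predicts for the (3R) alcohol, it should give the (2S,3R) syn hydroxy ester F5. LiBH4 reduction of the ester returns to diol 35.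

3. Step 7. Elimination of the anomeric sulfonate may be incomplete, and the enol ether may hydrate or oligomerise under acid during work-up. The fallback replaces ionisation by an oxidative syn-elimination and sets out from lactol 13. N-(Phenylseleno)phthalimide and Bu3P should give the anomeric phenyl selenide F6. NaIO4 with NaHCO3 in MeOH–H2O oxidises it to the selenoxide F7, which eliminates at room temperature in the presence of iPr2NH across C7–C8 and returns to 15.

Further compounds

F1 | step 11 | 4-[(1S,2S,5S)-6-(phenylsulfonyl)-3,7-dioxabicyclo[3.3.0]octan-2-yl]-2,6-dimethoxyphenyl methanesulfonate | O=S(=O)(c1ccccc1)C1OC[C@@H]2[C@H]1CO[C@@H]2c1cc(OC)c(OS(C)(=O)=O)c(OC)c1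
F2 | step 15 | ethyl {4-[(1S,2S,5S,6R)-6-(4-benzyloxy-3-methoxyphenyl)-3,7-dioxabicyclo[3.3.0]octan-2-yl]-2,6-dimethoxyphenoxy}acetate | COc1cc([C@@H]2OC[C@@H]3[C@H]2CO[C@@H]3c2cc(OC)c(OCC(=O)OCC)c(OC)c2)ccc1OCc1ccccc1
F3 | step 15 | ethyl 3-(4-benzyloxy-3,5-dimethoxyphenyl)-3-hydroxy-2-(aryloxy)propanoate, aryl as in F2, isomer mixture at C2 and C3 | COc1cc([C@@H]2OC[C@@H]3[C@H]2CO[C@@H]3c2cc(OC)c(OC(C(=O)OCC)C(O)c4cc(OC)c(OCc5ccccc5)c(OC)c4)c(OC)c2)ccc1OCc1ccccc1
F4 | step 15 | ethyl 3-(4-benzyloxy-3,5-dimethoxyphenyl)-3-oxo-2-(aryloxy)propanoate, aryl as in F2, C2 epimers | COc1cc([C@@H]2OC[C@@H]3[C@H]2CO[C@@H]3c2cc(OC)c(OC(C(=O)OCC)C(=O)c4cc(OC)c(OCc5ccccc5)c(OC)c4)c(OC)c2)ccc1OCc1ccccc1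
F5 | step 15 | ethyl (2S,3R)-3-(4-benzyloxy-3,5-dimethoxyphenyl)-3-hydroxy-2-(aryloxy)propanoate, aryl as in F2 | COc1cc([C@@H]2OC[C@@H]3[C@H]2CO[C@@H]3c2cc(OC)c(O[C@H](C(=O)OCC)[C@H](O)c4cc(OC)c(OCc5ccccc5)c(OC)c4)c(OC)c2)ccc1OCc1ccccc1
F6 | step 7 | 4-{(S)-(methoxymethoxy)[(3S)-5-(phenylselanyl)oxolan-3-yl]methyl}-2,6-dimethoxyphenyl methanesulfonate | COCO[C@@H]([C@@H]1COC([Se]c2ccccc2)C1)c1cc(OC)c(OS(C)(=O)=O)c(OC)c1
F7 | step 7 | 4-{(S)-(methoxymethoxy)[(3S)-5-(phenylseleninyl)oxolan-3-yl]methyl}-2,6-dimethoxyphenyl methanesulfonate | COCO[C@@H]([C@@H]1COC([Se](=O)c2ccccc2)C1)c1cc(OC)c(OS(C)(=O)=O)c(OC)c1
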